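**Retrosynthetic overview**
1. The target is a flavone (rings A, C and B) whose C3 and O2' are bridged by CH2–CH2–C(CH3)2, giving an eight-membered oxocine ring (C3, C2, C1', C2', O, CMe2, CH2, CH2). The last step only frees the 5- and 4'-phenols from benzyl ethers.
2. Key disconnection: the oxocine ring is cut at both of its bonds to ring C, C3–CH2 and C2–C1'. A one-flask palladium domino (B-alkyl Suzuki–Miyaura coupling, then C–H arylation) should make both, as a [6+2] annulation of a six-atom ring B unit (C1'–Br … CH2–B) onto the C2=C3 unit of a 3-iodochromone.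
3. Enabling feature: the vinylogous ester O1–C2=C3–C4=O of ring C. C3 takes iodine and then reacts as an α-iodo enone, and C2–H, flanked by the ring oxygen O1 and conjugated to C4=O, is the one acidic sp2 C–H that the gem-dimethyl ether tether on O2' of ring B can reach.
4. Ring order: rings A and B are bought; ring C is closed from an ortho-hydroxyacetophenone by enaminone formation and iodocyclisation; the oxocine ring is closed last, in the key step.
5. The C5 bridge is carried on ring B as a 1,1-dimethylallyl aryl ether (propargylic etherification, semihydrogenation) and is hydroborated in the key step.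

Key step: step 6

Remark: the target has no stereocentre and the biaryl axis inside the eight-membered ring is taken as configurationally mobile, so no stereocontrol is needed; 5-(benzyloxy)-2-bromophenol is taken as a purchasable building block.

**Step 1**
Reactants: 1 1-(2,6-dihydroxy-4-methoxyphenyl)ethan-1-one
Product: 2 1-[2-(benzyloxy)-6-hydroxy-4-methoxyphenyl]ethan-1-one
Conditions: BnBr (1.05 equiv), K2CO3, acetone, reflux
Reagents that add atoms: benzyl bromide, BrCc1ccccc1
Why: Williamson etherification of the symmetric diol should stop at the mono-ether, because the remaining phenol is locked in a hydrogen bond to the acetyl carbonyl and is far less nucleophilic.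

**Step 2**
Reactants: 2 1-[2-(benzyloxy)-6-hydroxy-4-methoxyphenyl]ethan-1-one
Product: 3 (E)-1-[2-(benzyloxy)-6-hydroxy-4-methoxyphenyl]-3-(dimethylamino)prop-2-en-1-one
Conditions: DMF-DMA, toluene, 95 °C
Reagents that add atoms: N,N-dimethylformamide dimethyl acetal, COC(OC)N(C)C
Why: Enaminone condensation of a methyl ketone with an amide acetal is standard for ortho-hydroxyacetophenones and spares the hydrogen-bonded phenol, the E geometry being that of the favoured trans push–pull enaminone.

**Step 3**
Reactants: 3 (E)-1-[2-(benzyloxy)-6-hydroxy-4-methoxyphenyl]-3-(dimethylamino)prop-2-en-1-one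
Product: 4 5-(benzyloxy)-3-iodo-7-methoxy-4H-chromen-4-one
Conditions: I2, MeOH, rt
Reagents that add atoms: iodine, II
Why: Iodine-mediated cyclisation of an ortho-hydroxyaryl enaminone (α-iodination, 6-endo attack of the phenol on the iminium carbon, loss of dimethylamine) is the standard entry to 3-iodochromones, the enaminone α-carbon being more nucleophilic than ring A.

**Step 4**
Reactants: 5 5-(benzyloxy)-2-bromophenol; 6 3-chloro-3-methylbut-1-yne
Product: 7 4-(benzyloxy)-1-bromo-2-[(2-methylbut-3-yn-2-yl)oxy]benzene
Conditions: CuCl2·2H2O (1 mol %), DBU, MeCN, 0 °C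
Reagents that add atoms: none
Why: Copper-catalysed propargylic etherification of a phenol with a tertiary propargylic chloride (copper acetylide-derived electrophile) is the usual route to aryl 1,1-dimethylpropargyl ethers and should tolerate the ortho bromide.

**Step 5**
Reactants: 7 4-(benzyloxy)-1-bromo-2-[(2-methylbut-3-yn-2-yl)oxy]benzene
Product: 8 4-(benzyloxy)-1-bromo-2-[(2-methylbut-3-en-2-yl)oxy]benzene
Conditions: H2 (1 atm), Pd/CaCO3 poisoned with Pb(OAc)2, quinoline, EtOAc, rt
Reagents that add atoms: none
Why: Lindlar-type semihydrogenation should stop the terminal alkyne at the alkene on the poisoned catalyst, which does not cleave aryl bromides or benzyl ethers under these conditions.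

**Step 6**
Reactants: 8 4-(benzyloxy)-1-bromo-2-[(2-methylbut-3-en-2-yl)oxy]benzene; 4 5-(benzyloxy)-3-iodo-7-methoxy-4H-chromen-4-one
Product: 11 5,4'-di-O-benzylcyclointegrin, via B-alkyl-9-BBN adduct 9 (not isolated), via 3-alkylchromone aryl bromide 10 (not isolated)
Conditions: 9-BBN dimer (0.5 equiv), THF, 0 °C to rt; then 4, Pd(OAc)2 (10 mol %), PCy3·HBF4 (20 mol %), K3PO4·H2O, CsOPiv (30 mol %), DMA/THF, 0.02 M, 40 °C then 120 °C (sealed, same flask, no further addition)
Reagents that add atoms: 9-borabicyclo[3.3.1]nonane (9-BBN, used as its dimer), B1C2CCCC1CCC2 (its boron is held only in intermediate 9)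
Why: Anti-Markovnikov hydroboration of the monosubstituted alkene of 8 places boron on the terminal carbon, and zerovalent palladium then inserts first into the C3–I bond of 4 (an α-iodo enone, far faster than the electron-rich ortho-alkoxy aryl bromide), so that transmetalation from the borate and reductive elimination give the C3–CH2 bond of 10; on heating, the same catalyst inserts into the C–Br bond, and pivalate-assisted concerted metalation–deprotonation at C2–H followed by reductive elimination gives the C2–C1' bond. The closest known reaction types are the B-alkyl Suzuki–Miyaura coupling of α-iodo enones and 3-iodochromones, the intramolecular direct arylation of enone and heteroarene C–H bonds under Pd(OAc)2/PCy3/pivalate, and one-pot Suzuki/direct-arylation dominos. The eight-membered oxocine ring is closed at the biaryl bond through a nine-membered palladacycle, formally an 8-endo attack on the C2=C3 bond, helped by the gem-dimethyl group and by four sp2 ring atoms; a carbopalladation/β-hydride elimination alternative would give the exocyclic 3-alkylidene flavanone, which should tautomerise to the same flavone under the basic conditions. No stereocentre is formed. Chemoselectivity (iodide before bromide) rests on the large difference in oxidative-addition rate and on the temperature programme, site selectivity on C2–H being the only acidic sp2 C–H within reach of the tether, and oligomerisation is held back by dilution.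

**Step 7**
Reactants: 11 5,4'-di-O-benzylcyclointegrin
Product: 12 cyclointegrin
Conditions: H2 (1 atm), Pd/C, EtOAc/MeOH, rt
Reagents that add atoms: none
Why: Hydrogenolysis of the two aryl benzyl ethers on Pd/C should leave the tetrasubstituted C2=C3 bond of the flavone, the tertiary alkyl aryl ether and the methyl ether untouched.

**Compound list**
1 | 1-(2,6-dihydroxy-4-methoxyphenyl)ethan-1-one | CC(=O)c1c(O)cc(OC)cc1O | starting material
2 | 1-[2-(benzyloxy)-6-hydroxy-4-methoxyphenyl]ethan-1-one | CC(=O)c1c(O)cc(OC)cc1OCc1ccccc1 | intermediate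
3 | (E)-1-[2-(benzyloxy)-6-hydroxy-4-methoxyphenyl]-3-(dimethylamino)prop-2-en-1-one | CN(C)/C=C/C(=O)c1c(O)cc(OC)cc1OCc1ccccc1 | intermediate
4 | 5-(benzyloxy)-3-iodo-7-methoxy-4H-chromen-4-one | COc1cc(OCc2ccccc2)c2c(=O)c(I)coc2c1 | intermediate
5 | 5-(benzyloxy)-2-bromophenol | Oc1cc(OCc2ccccc2)ccc1Br | starting material
6 | 3-chloro-3-methylbut-1-yne | C#CC(C)(C)Cl | starting material
7 | 4-(benzyloxy)-1-bromo-2-[(2-methylbut-3-yn-2-yl)oxy]benzene | C#CC(C)(C)Oc1cc(OCc2ccccc2)ccc1Br | intermediate
8 | 4-(benzyloxy)-1-bromo-2-[(2-methylbut-3-en-2-yl)oxy]benzene | C=CC(C)(C)Oc1cc(OCc2ccccc2)ccc1Br | intermediate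
9 | 9-{3-[5-(benzyloxy)-2-bromophenoxy]-3-methylbutyl}-9-borabicyclo[3.3.1]nonane (B-alkyl-9-BBN adduct) | CC(C)(CCB1C2CCCC1CCC2)Oc1cc(OCc2ccccc2)ccc1Br | intermediate
10 | 5-(benzyloxy)-3-{3-[5-(benzyloxy)-2-bromophenoxy]-3-methylbutyl}-7-methoxy-4H-chromen-4-one (3-alkylchromone aryl bromide) | COc1cc(OCc2ccccc2)c2c(=O)c(CCC(C)(C)Oc3cc(OCc4ccccc4)ccc3Br)coc2c1 | intermediate
11 | 5,4'-di-O-benzylcyclointegrin (flavone with 5-OBn, 7-OMe, 4'-OBn; C3 and O2' bridged by CH2CH2CMe2) | COc1cc(OCc2ccccc2)c2c(=O)c3c(oc2c1)-c1ccc(OCc2ccccc2)cc1OC(C)(C)CC3 | intermediate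
12 | cyclointegrin (5,4'-dihydroxy-7-methoxyflavone; C3 and O2' bridged by CH2CH2CMe2 in an eight-membered oxocine ring; achiral) | COc1cc(O)c2c(=O)c3c(oc2c1)-c1ccc(O)cc1OC(C)(C)CC3 | target

**Step count and risks**
Total step count: 7. Longest linear sequence: 5 steps (1, 2, 3, 6, 7).

Steps most likely to fail:

Step 6. Process at risk: the ring-closing C–H arylation has to pass through a medium-ring palladacycle. It may be outrun by intermolecular arylation, by hydrodebromination, or by base-induced opening of the pyranone at 120 °C, so the domino could stall at the open-chain stage or drain into oligomers. Fallback (known chemistry; the oxocine ring is closed at its ether C–O bond instead of at its two C–C bonds): it sets out from 2, which is O-acylated with 2,4-bis(benzyloxy)benzoic acid (EDC, DMAP, CH2Cl2) to the aryl ester 2-acetyl-3-(benzyloxy)-5-methoxyphenyl 2,4-bis(benzyloxy)benzoate F1. Baker–Venkataraman rearrangement (KOH, pyridine, 50 °C) should give the 1,3-diketone F2, C-prenylation at the central carbon (prenyl bromide, K2CO3, acetone) the C-prenylated diketone F3, and acid-catalysed cyclodehydration (TsOH, toluene, 60 °C) the 3-prenylflavone tribenzyl ether F4. Debenzylation that spares the alkene (BCl3, pentamethylbenzene, CH2Cl2, −78 °C) should give integrin F5. Its 2'-hydroxyl should then add in the Markovnikov sense to the protonated prenyl group (TsOH, benzene, reflux) and close the eight-membered ring; the fallback comes back to the route at 12.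

Step 5. Process at risk: over-reduction of the terminal alkyne to the ethyl ether, or hydrogenolysis of the C–Br bond on palladium. Fallback (the alkyne itself becomes the coupling partner, so neither semihydrogenation nor hydroboration is needed): it sets out from 7, which is joined to iodochromone 4 in a Sonogashira coupling (Pd(PPh3)2Cl2, CuI, Et3N, THF, rt; the vinyl iodide reacts, the aryl bromide does not) to give the enyne 5-(benzyloxy)-3-{3-[5-(benzyloxy)-2-bromophenoxy]-3-methylbut-1-yn-1-yl}-7-methoxy-4H-chromen-4-one F6. Saturation of the triple bond with diimide (TsNHNH2, NaOAc, DME/H2O, 80 °C) should leave the C–Br bond, the benzyl ethers and the polarised C2=C3 bond alone and comes back to the route at 10, which is then isolated and closed to 11 under the arylation conditions of step 6.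

Step 4. Process at risk: slow O-alkylation of the hindered, weakly nucleophilic ortho-bromophenoxide, with loss of HCl from the tertiary chloride. Fallback (π-allyl chemistry instead of propargylic substitution plus semihydrogenation): it sets out from 5, which is O-allylated with tert-butyl (2-methylbut-3-en-2-yl) carbonate under zerovalent-palladium catalysis (Pd(PPh3)4, THF, 0 °C; Tsuji–Trost etherification, branched ether under kinetic control). It comes back to the route at 8 directly, so steps 4 and 5 both drop out; it makes no new compound F0.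

**Further compounds**
F1 | step 6 | 2-acetyl-3-(benzyloxy)-5-methoxyphenyl 2,4-bis(benzyloxy)benzoate | CC(=O)c1c(OC(=O)c2ccc(OCc3ccccc3)cc2OCc2ccccc2)cc(OC)cc1OCc1ccccc1
F2 | step 6 | 1-[2-(benzyloxy)-6-hydroxy-4-methoxyphenyl]-3-[2,4-bis(benzyloxy)phenyl]propane-1,3-dione | COc1cc(O)c(C(=O)CC(=O)c2ccc(OCc3ccccc3)cc2OCc2ccccc2)c(OCc2ccccc2)c1
F3 | step 6 | 1-[2-(benzyloxy)-6-hydroxy-4-methoxyphenyl]-3-[2,4-bis(benzyloxy)phenyl]-2-(3-methylbut-2-en-1-yl)propane-1,3-dione | COc1cc(O)c(C(=O)C(CC=C(C)C)C(=O)c2ccc(OCc3ccccc3)cc2OCc2ccccc2)c(OCc2ccccc2)c1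
F4 | step 6 | 5-(benzyloxy)-2-[2,4-bis(benzyloxy)phenyl]-7-methoxy-3-(3-methylbut-2-en-1-yl)-4H-chromen-4-one | COc1cc(OCc2ccccc2)c2c(=O)c(CC=C(C)C)c(-c3ccc(OCc4ccccc4)cc3OCc3ccccc3)oc2c1
F5 | step 6 | integrin, 2-(2,4-dihydroxyphenyl)-5-hydroxy-7-methoxy-3-(3-methylbut-2-en-1-yl)-4H-chromen-4-one | COc1cc(O)c2c(=O)c(CC=C(C)C)c(-c3ccc(O)cc3O)oc2c1
F6 | step 5 | 5-(benzyloxy)-3-{3-[5-(benzyloxy)-2-bromophenoxy]-3-methylbut-1-yn-1-yl}-7-methoxy-4H-chromen-4-one | COc1cc(OCc2ccccc2)c2c(=O)c(C#CC(C)(C)Oc3cc(OCc4ccccc4)ccc3Br)coc2c1
F0 | step 4 | none | none
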